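Hold the charge fixed: by 30 min each of the four flasks has taken in 0.050 M of J and 0.0650 M of E, so they part by history, not by charge.

| flask | J | E | remark | time |
|---|---|---|---|---|
| south-east | 0.050 M | 0.065 M | run made earlier |  |
| north-west | 0.070 M | 0.065 M | run made earlier |  |
| north | 0.11 M | 0.065 M | run made earlier |  |
| north-east | 0.050 M | 0.098 M | run made earlier |  |
| Saturday's | 0.050 M | 0.0650 M (in portions, 5, over 30 min) | first portion at the start, last at 30 min | 50 min |
| Tuesday's | 0.050 M | 0.0650 M | everything together at the start | 50 min |
| Thursday's | 0.050 M (fed, over 30 min) | 0.0650 M | all else is in the flask from the start; the feed brings no volume worth counting | 50 min |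
| Wednesday's | 0.050 M | 0.0650 M (fed, over 30 min) | all else is in the flask from the start; the feed brings no volume worth counting | 50 min |

| run | time / min | X / % |
|---|---|---|
| south-east | 10.0 | 10.2 |
| south-east | 20.0 | 21.4 |
| south-east | 30.0 | 27.0 |
| south-east | 40.0 | 27.9 |
| south-east | 50.0 | 29.4 |
| north-west | 10.0 | 16.6 |
| north-west | 20.0 | 23.9 |
| north-west | 30.0 | 25.1 |
| north-west | 40.0 | 24.3 |
| north-west | 50.0 | 23.6 |
| north | 10.0 | 20.1 |
| north | 20.0 | 16.6 |
| north | 30.0 | 15.2 |
| north | 40.0 | 12.3 |
| north | 50.0 | 10.3 |
| north-east | 10.0 | 28.9 |
| north-east | 20.0 | 45.6 |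
| north-east | 30.0 | 47.1 |
| north-east | 40.0 | 45.3 |
| north-east | 50.0 | 42.5 |

(readings scatter by 0.5 percentage points)

- the flask with the highest amount of X, in percent of the J charged ("all alike" if they lie within 1.5 percentage points) (Saturday's / Tuesday's / Thursday's / Wednesday's / all alike)
- final X, as a percentage of the J charged, in Saturday's
- final X, as a percentage of the J charged, in Tuesday's
- final X, as a percentage of the J charged, in Thursday's
- final X, as a percentage of the J charged, in Wednesday's

- percentages count the J that a species holds: one G counts as two
- reactions considered so far: J + E + X -> 2 X; J + E -> X; E + X -> Z; E <-> L; J + X -> G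

Bracket final X with the south-east run, which is Tuesday's recipe read in advance. Take the time an average part of a dosed charge stays outside the flask: 15.0 min, the mean lag. It comes out the same for the equal portions and for the steady feed.

Roof, age 50 min: 29.4 %
Floor, whole charge in for 20.0 min: 21.4 %
Tightened, mean age 35.0 min: between 27.0 % and 27.9 %, so 27.4 %

Put Tuesday's at the roof, and Saturday's and Wednesday's at the tightened value. The gap of 2 percentage points is wider than the margin of 1.5 points, though not by much, so name Tuesday's.

Keep Thursday's out. There E sits from the start while J arrives at a steady rate, and X hangs hard on E: at 30.0 min the north-east run reads 47.1 % against 27.0 %. Set Thursday's at the floor or under it.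

The forecast gave Tuesday's the lead, with 29 % there, 28 % for Saturday's, 26.5 % for Wednesday's and 20 % for Thursday's, under the floor: “Thursday's should be lowest”.

The flasks give Tuesday's 29.0 %, Wednesday's 26.8 %, Saturday's 26.3 % and Thursday's 19.9 %, so Tuesday's leads, by 2.2 points.

    J + E + X → 2 X (k = 2.80 /M²/s)
    J + E → X (k = 0.00110 /M/s)
    E + X → Z (k = 0.00930 /M/s)
    E ⇌ L (K = 2.00, k = 0.00190 /s)
    J + X → G (k = 0.0170 /M/s)

Thursday's ends under the floor. In Thursday's, the mid-point of turnover up to 50 min falls far earlier for the step from E to L, at 2.89 min, than for the step from J + E + X to 2 X, at 38.1 min. Against 500 min of standing, the same mean lag of 15.0 min is a small delay, and the gap of 9.1 points between Tuesday's and Thursday's shrinks to 0.51 points, with Tuesday's at 7.22 % and Thursday's at 6.71 %.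

The data were generated by integration with constants of no real substance, and the scatter is random.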